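**Retrosynthetic overview**
1. 18 ⇐ 13 + 16 (cross-metathesis, then diimide). 13 ⇐ 10 + 11: the C3–CH2 bond at the quaternary peroxy carbon C3 of the 1,2-dioxane is cut, because C3 is the one dioxane carbon that can be drawn at the ketone level (cyclic peroxycarbenium ion 12 + allylsilane); C3 is set from C4a.
2. 10 ⇐ 7: the 1,2-dioxane (C3–O2 and O1–C7a bonds) is closed on the finished butenolide by ozonolysis in methanol and 6-exo peroxy-Michael addition; C7a follows from C4a through the cis ring fusion.
3. 7 ⇐ 1: C4a is bought as (S)-2-methylglycidol; cuprate opening, oxidation and a ketenylidene-phosphorane annulation give the butenolide.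
4. Ring order: γ-lactone (step 3), then 1,2-dioxane (step 4), then the C3 quaternary stereocentre on the bicycle (step 5).

Key step: step 5

Assumption: (S)-2-methylglycidol is taken as a purchasable, enantiopure building block; locants are those of furo[3,2-c][1,2]dioxin-6-one (O1, O2, C3, C4, C4a, O5, C6, C7, C7a), and the target is (3S,4aR,7aR), with the two methyl groups cis and the side chain cis to the lactone oxygen.

Step 1
Reactants: 1 (S)-2-methylglycidol; 2 isopropenylmagnesium bromide
Product: 3 (2R)-2,4-dimethylpent-4-ene-1,2-diol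
Conditions: 2 (2.5 equiv), CuI (10 mol%), THF, −30 to 0 °C; aq NH4Cl
Reagents that add atoms: none
Why: Copper-catalysed Grignard opening of the 2,2-disubstituted epoxide is an SN2 attack at the unsubstituted CH2, so the quaternary carbinol carbon (the later C4a) is not touched and keeps its configuration, the first equivalent of 2 being spent on the free OH.

Step 2
Reactants: 3 (2R)-2,4-dimethylpent-4-ene-1,2-diol
Product: 4 (2R)-2-hydroxy-2,4-dimethylpent-4-enal
Conditions: SO3·pyridine, DMSO, Et3N, CH2Cl2, 0 °C; used crude
Reagents that add atoms: none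
Why: Parikh–Doering oxidation can convert only the primary alcohol, and the aldehyde formed has no α-hydrogen, so the stereocentre cannot epimerise.

Step 3
Reactants: 4 (2R)-2-hydroxy-2,4-dimethylpent-4-enal; 5 (triphenylphosphoranylidene)ketene
Product: 7 (5R)-5-methyl-5-(2-methylprop-2-en-1-yl)furan-2(5H)-one, via acyl ylide ester 6 (not isolated)
Conditions: 5 (1.2 equiv), toluene, 90 °C
Reagents that add atoms: none
Why: The tertiary OH adds across the ketene C=C of 5 to give the stabilised ylide 6, whose intramolecular Wittig reaction with the neighbouring aldehyde can only give the ring (cis) alkene of the butenolide.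

Step 4
Reactants: 7 (5R)-5-methyl-5-(2-methylprop-2-en-1-yl)furan-2(5H)-one
Product: 10 (4aR,7aR)-3-methoxy-3,4a-dimethyltetrahydro-3H-furo[3,2-c][1,2]dioxin-6(4H)-one, via carbonyl oxide 8 (not isolated), via hydroperoxy ketal 9 (not isolated)
Conditions: O3, CH2Cl2/MeOH (4:1), −78 °C (Sudan Red 7B end point), N2 purge; evaporate; then Et2NH (0.3 equiv), CF3CH2OH, 0 °C to rt
Reagents that add atoms: ozone O=[O+][O-]; methanol CO
Why: Ozone attacks the electron-rich 1,1-disubstituted alkene far faster than the conjugated butenolide alkene (Criegee ozonolysis), the more substituted carbonyl oxide 8 is trapped by methanol as hydroperoxy ketal 9, and amine-mediated 6-exo-trig oxa-Michael addition of the OOH group to the butenolide β-carbon closes the 1,2-dioxane, the short tether allowing only the cis ring fusion so that C7a follows from C4a (the ketal carbon C3 forms as a mixture that does not matter).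

Step 5
Reactants: 10 (4aR,7aR)-3-methoxy-3,4a-dimethyltetrahydro-3H-furo[3,2-c][1,2]dioxin-6(4H)-one; 11 allyltrimethylsilane
Product: 13 (3S,4aR,7aR)-3,4a-dimethyl-3-(prop-2-en-1-yl)tetrahydro-3H-furo[3,2-c][1,2]dioxin-6(4H)-one, via peroxycarbenium triflate 12 (not isolated)
Conditions: 11 (3 equiv), TMSOTf (0.3 equiv), CH2Cl2, −78 to −40 °C
Reagents that add atoms: none
Why: TMSOTf silylates the more basic methoxy oxygen of the mixed peroxyketal, MeOSiMe3 leaves, and the cyclic peroxycarbenium ion 12 (C3=O2+) is captured at C3 by the allylsilane with loss of the silyl group, which is the Hosomi–Sakurai allylation of a peroxyketal and the peroxide analogue of a Lewis acid-mediated C-glycosylation. No ring is closed; the step forms the C3–CH2 bond and the quaternary peroxy stereocentre C3, and both C3 epimers of 10 converge on the same cation. The cation should prefer the half-chair in which the C4a acyloxy oxygen O5 is pseudoaxial and the C4a methyl pseudoequatorial (C4a displaced from the C4–C3–O2–O1 plane toward the O5 face, C7a toward the methyl face), and attack along the axial trajectory that leads directly to a chair takes place on the face of this axial oxygen. The allyl group should therefore end up cis to the lactone oxygen and the C3 methyl cis to the C4a methyl, which is the (3S) configuration of the target. The other chair-like attack would need the inverted half-chair with the C4a methyl axial and syn to the incoming nucleophile, and attack on the preferred half-chair from the methyl face would pass through a twist-boat, so the quaternary C4a centre secures the facial selectivity. The step also needs ionisation of the exocyclic C–OMe bond and not of the ring C–OO bond, as is usual for monoperoxyketals, and an excess of 11 at low temperature so that C–C bond formation outruns proton loss or fragmentation of 12.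

Step 6
Reactants: 14 11-bromoundec-1-ene; 15 phenylmagnesium bromide
Product: 16 11-phenylundec-1-ene
Conditions: 15 (1.3 equiv), Li2CuCl4 (3 mol%), THF, 0 °C to rt
Reagents that add atoms: none
Why: Copper-catalysed cross-coupling of a primary alkyl bromide with an aryl Grignard reagent (Kochi-type) should proceed cleanly, the remote terminal alkene being inert.

Step 7
Reactants: 13 (3S,4aR,7aR)-3,4a-dimethyl-3-(prop-2-en-1-yl)tetrahydro-3H-furo[3,2-c][1,2]dioxin-6(4H)-one; 16 11-phenylundec-1-ene
Product: 17 (3S,4aR,7aR)-3,4a-dimethyl-3-[(2E)-12-phenyldodec-2-en-1-yl]tetrahydro-3H-furo[3,2-c][1,2]dioxin-6(4H)-one (E/Z mixture expected, E drawn)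
Conditions: 16 (3 equiv), Grubbs II (5 mol%), CH2Cl2, 40 °C
Reagents that add atoms: none
Why: Olefin cross-metathesis of two unhindered terminal alkenes with 16 in excess is driven by loss of ethylene, the dialkyl peroxide and the lactone are tolerated by the ruthenium carbene, and the alkene geometry is of no consequence.

Step 8
Reactants: 17 (3S,4aR,7aR)-3,4a-dimethyl-3-[(2E)-12-phenyldodec-2-en-1-yl]tetrahydro-3H-furo[3,2-c][1,2]dioxin-6(4H)-one
Product: 18 plakortolide K, (3S,4aR,7aR)-3,4a-dimethyl-3-(12-phenyldodecyl)tetrahydro-3H-furo[3,2-c][1,2]dioxin-6(4H)-one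
Conditions: KO2CN=NCO2K (excess, in portions), AcOH, MeOH/CH2Cl2, 0 °C to rt
Reagents that add atoms: none
Why: Diimide generated in the flask transfers H2 in a concerted syn manner to the nonpolar C=C only and should leave the O–O bond, the lactone and the arene untouched, whereas catalytic hydrogenation would cleave the peroxide.

**Compound list**
1 | (S)-2-methylglycidol, (S)-(2-methyloxiran-2-yl)methanol | C[C@]1(CO)CO1 | starting material
2 | isopropenylmagnesium bromide | CC(=C)[Mg]Br | starting material
3 | (2R)-2,4-dimethylpent-4-ene-1,2-diol | CC(=C)C[C@@](C)(O)CO | intermediate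
4 | (2R)-2-hydroxy-2,4-dimethylpent-4-enal | CC(=C)C[C@@](C)(O)C=O | intermediate
5 | (triphenylphosphoranylidene)ketene | O=C=C=P(c1ccccc1)(c1ccccc1)c1ccccc1 | starting material
6 | (2R)-2,4-dimethyl-1-oxopent-4-en-2-yl (triphenyl-λ5-phosphanylidene)acetate | CC(=C)C[C@@](C)(OC(=O)C=P(c1ccccc1)(c1ccccc1)c1ccccc1)C=O | intermediate
7 | (5R)-5-methyl-5-(2-methylprop-2-en-1-yl)furan-2(5H)-one | CC(=C)C[C@@]1(C)OC(=O)C=C1 | intermediate
8 | carbonyl oxide of (5R)-5-methyl-5-(2-oxopropyl)furan-2(5H)-one | CC(=[O+][O-])C[C@@]1(C)OC(=O)C=C1 | intermediate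
9 | (5R)-5-(2-hydroperoxy-2-methoxypropyl)-5-methylfuran-2(5H)-one (both ketal epimers) | COC(C)(OO)C[C@@]1(C)OC(=O)C=C1 | intermediate
10 | (4aR,7aR)-3-methoxy-3,4a-dimethyltetrahydro-3H-furo[3,2-c][1,2]dioxin-6(4H)-one (both C3 epimers) | COC1(C)C[C@@]2(C)OC(=O)C[C@H]2OO1 | intermediate
11 | allyltrimethylsilane | C=CC[Si](C)(C)C | starting material
12 | (4aR,7aR)-3,4a-dimethyl-6-oxo-4,4a,7,7a-tetrahydro-6H-furo[3,2-c][1,2]dioxin-2-ium triflate | CC=1C[C@@]2(C)OC(=O)C[C@H]2O[O+]=1.[O-]S(=O)(=O)C(F)(F)F | intermediate
13 | (3S,4aR,7aR)-3,4a-dimethyl-3-(prop-2-en-1-yl)tetrahydro-3H-furo[3,2-c][1,2]dioxin-6(4H)-one | C[C@]1(CC=C)C[C@@]2(C)OC(=O)C[C@H]2OO1 | intermediate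
14 | 11-bromoundec-1-ene | C=CCCCCCCCCCBr | starting material
15 | phenylmagnesium bromide | Br[Mg]c1ccccc1 | starting material
16 | 11-phenylundec-1-ene | C=CCCCCCCCCCc1ccccc1 | intermediate
17 | (3S,4aR,7aR)-3,4a-dimethyl-3-[(2E)-12-phenyldodec-2-en-1-yl]tetrahydro-3H-furo[3,2-c][1,2]dioxin-6(4H)-one | C[C@]1(C/C=C/CCCCCCCCCc2ccccc2)C[C@@]2(C)OC(=O)C[C@H]2OO1 | intermediate
18 | plakortolide K, (3S,4aR,7aR)-3,4a-dimethyl-3-(12-phenyldodecyl)tetrahydro-3H-furo[3,2-c][1,2]dioxin-6(4H)-one | C[C@]1(CCCCCCCCCCCCc2ccccc2)C[C@@]2(C)OC(=O)C[C@H]2OO1 | target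

**Step count**
Total: 8 steps. Longest linear sequence: 7 steps (steps 1, 2, 3, 4, 5, 7, 8 from compound 1).

**Steps most likely to fail**

Step 5. The capture of the peroxycarbenium ion may show poor facial selectivity (attack through the twist-boat or through the inverted half-chair), or the cation may lose a proton or fragment before the C–C bond forms. The fallback makes the C3–O bond by radical oxygenation instead, at the price of stereocontrol at C3. It sets out from butenolide 7 and bromide 14. Copper-catalysed coupling of 14 with 2-phenylethylmagnesium chloride should give 13-phenyltridec-1-ene F1. Cross-metathesis of F1 with the 1,1-disubstituted alkene of 7 (Hoveyda–Grubbs II, CH2Cl2, 40 °C) should give the trisubstituted alkene (5R)-5-methyl-5-(2-methyl-14-phenyltetradec-2-en-1-yl)furan-2(5H)-one F2. Mukaiyama–Isayama hydroperoxysilylation (Co(thd)2, O2, Et3SiH, ClCH2CH2Cl) should give the tertiary silyl peroxide (5R)-5-methyl-5-[2-methyl-14-phenyl-2-(triethylsilylperoxy)tetradecyl]furan-2(5H)-one F3 as both epimers. Fluoride (TBAF, THF, 0 °C) should free the hydroperoxide (5R)-5-(2-hydroperoxy-2-methyl-14-phenyltetradecyl)-5-methylfuran-2(5H)-one F4, which should close by the same 6-exo peroxy-Michael addition to 18 together with its C3 epimer, (3R,4aR,7aR)-3,4a-dimethyl-3-(12-phenyldodecyl)tetrahydro-3H-furo[3,2-c][1,2]dioxin-6(4H)-one F5, to be removed by chromatography. The fallback comes back to the route at 18.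

Step 4. Ozone may also cleave the butenolide alkene, or the hydroperoxy ketal may be consumed by the formaldehyde set free or by base-induced Kornblum–DeLaMare decomposition during the one-pot ring closure. The fallback separates alkene cleavage from peroxide formation and sets out from 7. Lemieux–Johnson cleavage (OsO4 cat., NaIO4, 2,6-lutidine, dioxane/H2O) should give the ketone (5R)-5-methyl-5-(2-oxopropyl)furan-2(5H)-one F6. Perketalisation of the isolated ketone (urea·H2O2, Sc(OTf)3 cat., MeOH) should then give hydroperoxy ketal 9 free of formaldehyde, and Et2NH in CF3CH2OH should close it to 10. The fallback comes back to the route at 9 and from there at 10.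

Step 3. O-Acylation of the hindered tertiary alcohol by the ylide may be slow, so that the α-hydroxy aldehyde oligomerises or undergoes α-ketol rearrangement at 90 °C. The fallback forms the C=C bond first at low temperature and the C–O bond afterwards, and sets out from 4. Still–Gennari olefination (methyl bis(2,2,2-trifluoroethyl)phosphonoacetate, KHMDS, 18-crown-6, THF, −78 °C) should give methyl (2Z,4R)-4-hydroxy-4,6-dimethylhepta-2,6-dienoate F7. Acid-catalysed lactonisation (PPTS, CH2Cl2) should then give 7, where the fallback comes back to the route.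

**Further compounds**
F1 | step 5 | 13-phenyltridec-1-ene | C=CCCCCCCCCCCCc1ccccc1
F2 | step 5 | (5R)-5-methyl-5-(2-methyl-14-phenyltetradec-2-en-1-yl)furan-2(5H)-one (E/Z) | CC(=CCCCCCCCCCCCc1ccccc1)C[C@@]1(C)OC(=O)C=C1
F3 | step 5 | (5R)-5-methyl-5-[2-methyl-14-phenyl-2-(triethylsilylperoxy)tetradecyl]furan-2(5H)-one (both epimers) | CC[Si](CC)(CC)OOC(C)(CCCCCCCCCCCCc1ccccc1)C[C@@]1(C)OC(=O)C=C1
F4 | step 5 | (5R)-5-(2-hydroperoxy-2-methyl-14-phenyltetradecyl)-5-methylfuran-2(5H)-one (both epimers) | CC(OO)(CCCCCCCCCCCCc1ccccc1)C[C@@]1(C)OC(=O)C=C1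
F5 | step 5 | (3R,4aR,7aR)-3,4a-dimethyl-3-(12-phenyldodecyl)tetrahydro-3H-furo[3,2-c][1,2]dioxin-6(4H)-one | C[C@@]1(CCCCCCCCCCCCc2ccccc2)C[C@@]2(C)OC(=O)C[C@H]2OO1
F6 | step 4 | (5R)-5-methyl-5-(2-oxopropyl)furan-2(5H)-one | CC(=O)C[C@@]1(C)OC(=O)C=C1
F7 | step 3 | methyl (2Z,4R)-4-hydroxy-4,6-dimethylhepta-2,6-dienoate | CC(=C)C[C@@](C)(O)/C=C\C(=O)OC
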